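## Structural features

The target is a monocyclic oxolane (O1, C2, C3, C4, C5) with a 3,4,5-trimethoxyphenyl group on C2, a hydroxymethyl group on C3 and a 2,4,5-trimethoxybenzyl group on C4; C5 is an unsubstituted OCH2. C2, C3 and C4 are three contiguous stereocentres, all R, and the three substituents lie on one face of the ring (2,3-cis and 3,4-cis), the most congested of the four possible arrangements. Neither C3 nor C4 carries an acidifying group, so a wrong centre cannot be corrected by late equilibration, and equilibration at C2 would lead away from the all-cis isomer. The fragile elements are the benzylic C2–O1 bond (ionised by acid, open to hydrogenolysis), the very electron-rich 2,4,5-trimethoxyphenyl ring (nucleophilic and oxidisable) and, in unsaturated intermediates, the C2–H bond, which becomes doubly allylic and benzylic. The real difficulty is therefore the kinetic construction of the all-cis triad. The key step exploits the fact that C3 and C4 each bear one hydrogen and one carbon branch, with both hydrogens on the face opposite to the C2 aryl group. Each can thus be disguised as an exocyclic alkene carbon, which leaves C2 as the only stereocentre of the ring and lets the C3–C4 bond be made between an alkyne carbon and an alkene carbon joined through C5–O1–C2.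

## Logic of the disconnections

From 14 the hydroxyl is masked as a silyl ether (13), and in 13 the C4–H and benzylic C–H bonds are removed to give the exocyclic alkene of 12. This turns C4 into an sp2 carbon, so its configuration becomes a question of face selection only. The gain is one stereocentre less. The demand is a syn addition of hydrogen anti to the C3 and C2 substituents, without alkene migration, without cleavage of C2–O1, and with no free hydroxyl to steer the catalyst to the wrong face.

In 12 the O–Si bond is cut again (11), and in 11 the C–O bond of the hydroxymethyl carbon and the C3–H bond are cut, which leads through 10 to 9. C3 becomes sp2 as well, so 9 keeps C2 as its only stereocentre and both remaining centres follow from additions anti to one aryl group. The demand is an anti-Markovnikov hydration that picks the 1,1-disubstituted alkene over the trisubstituted one and delivers hydrogen to C3 from the face away from the aryl group.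

In 9 the C3–C4 bond is cut, which opens the ring to the acyclic 1,6-enyne 8. The bond lies between two sp2 carbons, so its formation raises no cis/trans question, and the cut separates the molecule into an allyl half and a propargyl half joined only by an ether oxygen. The demand is a 5-exo closure that ends in a 1,3-diene, leaves C2 untouched and does not let the product drift to the aromatic ring system.

In 8 the alkyne–aryl bond is cut, giving 6 and 7. This keeps the electron-rich arene out of the first steps and uses it as a purchased unit with the correct substitution. The demand is an sp–sp2 coupling that tolerates the allylic ether.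

In 6 the O–CH2 bond of the propargyl group is cut, giving 4 and 5. The C–O bond at the stereocentre is not the one formed, so the configuration of 4 is carried over unchanged. The demand is an O-alkylation under conditions that do not isomerise the propargyl group.

In 4 the absolute configuration is traced back to racemic 3 by a kinetic resolution, and in 3 the bond between the carbinol carbon and the vinyl group is cut, giving 1 and 2. Both are bulk chemicals. The demand is a resolution that leaves the R enantiomer as the unreacted alcohol in high enantiomeric purity.

## Other disconnections considered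

Alternative 1: The cut breaks three C–C bonds of the 2-oxygenated 4,5-dimethoxybenzene ring, leaving the all-cis oxolane with a prop-2-ynyl group on C4 (A2) and a pentacarbonylchromium methoxy(1-methoxyvinyl)carbene (A3). Forward, a Dötz benzannulation would join A2, A3 and one CO ligand of the zerovalent chromium complex to the phenol A1; O-methylation of A1 would give 13, and step 9 the target.
- In its favour: the regiochemistry follows from the terminal alkyne (its substituted carbon ends up next to the phenol carbon), the 2,4,5-oxygen pattern emerges correctly, and no stereocentre is touched.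
- Against it here: the cut is made in the one part of the molecule that poses no problem, since that ring can be bought as 7, while the all-cis triad of A2 still has to be made by other means. The step consumes a stoichiometric chromium complex with a delicate enol-ether-substituted carbene, cyclopentannulation competes with phenol formation, and a methylation is added.
- Comparison: structurally, the chosen plan spends its key step on the ring that carries the stereocentres and imports both arenes intact. Mechanistically, both are metal-templated ring constructions that create no stereocentre, and here the alternative is the equal of the chosen plan. In step economy it is clearly longer.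
- It is the better plan on one point: the benzyl-ring substitution is decided in the last C–C bond-forming step, which would serve a series of analogues, and no acid-labile diene is handled.

Alternative 2: The cut is the O1–C2 bond (with C2–H), which opens the ring to the γ-hydroxy aryl ketone A5, in equilibrium with its lactol anomers. Forward, BF3·OEt2 would ionise the lactol to the five-membered oxocarbenium ion and Et3SiH would deliver hydride to C2 from the face opposite to the two cis substituents, giving A4, the triisopropylsilyl ether of the target; desilylation would finish.
- In its favour: the step is stereoconvergent, C2 is set last under the control of two existing centres, the reagents are cheap and metal-free, and hydride delivery anti to the ring substituents is a well-founded expectation.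
- Against it here: the 3,4-relationship has to be created in an open chain, which calls for auxiliary- or catalyst-controlled C–C bond formation over several steps. The C3 centre is α to the ketone and next to the cationic carbon, so enolisation or proton loss could erase it. The cationic C2 also sits five atoms from the nucleophilic 2,4,5-trimethoxyphenyl ring, so Friedel–Crafts closure of a six-membered ring would compete with hydride capture.
- Comparison: structurally, this route closes the ring through a C–O bond after the carbon stereocentres exist; the chosen one closes it through C3–C4 before they exist. Mechanistically, it relies on a cation at C2, which the chosen plan never generates, but it needs no face-selective addition to an alkene. In step economy its endgame is shorter (two operations from A5 against four from 9), while the way to A5 is expected to be longer than the five steps to 9.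
- It is the better plan in two respects: all material converges on one stereoisomer at the decisive step, and no enantiomer need be discarded if A5 is made by asymmetric synthesis.

Alternative 3: The cut is the C2–C3 bond; the retron is the cis-fused furofuranone A6, which arises from the α-diazo-γ-butyrolactone A7 (aryl and ether arm trans). Forward, Rh2(OAc)4 would decompose A7 and the carbenoid at the lactone α-carbon would insert into a benzylic C–H bond of the ether arm (1,5-insertion). This forms C2–C3, closes the oxolane and sets C2 and C3. Cleavage of the lactone's benzylic C–O bond and reduction of the carboxyl group would then lead to 14.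
- In its favour: one catalytic step makes a ring, a C–C bond and two stereocentres; the C–H bond is doubly activated; and the cis ring fusion makes the 3,4-cis relationship a geometric necessity.
- Against it here: the target needs the C2 aryl group on the concave face of the bicycle, whereas the insertion transition state would be expected to place it on the convex face, which gives the C2 epimer. The carbenoid carbon has a β-hydrogen, so 1,2-hydride shift competes with insertion; the electron-rich arenes invite cyclopropanation and the ether oxygen invites ylide formation. Afterwards one benzylic C–O bond must be cleaved beside another, and the lactone template costs two redox steps.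
- Comparison: structurally, both plans close the oxolane through a C–C bond, but this one needs a sacrificial lactone ring. Mechanistically, it creates stereocentres in the ring-closing step under kinetic control that probably opposes the target at C2, whereas the chosen plan separates ring closure from stereocontrol. In step economy the two are comparable at best.
- It is the better plan on one point, since 3,4-cis is enforced by the ring fusion and not by facial selectivity, and it is the equal of the chosen plan in using only a catalytic amount of a precious metal.

Key step: step 5

Remark on the resolution: by the empirical size rule for lipases (aryl large, vinyl medium) the R alcohol is the enantiomer that is acylated, so a lipase resolution would leave the S alcohol; the R alcohol is therefore taken as the unreacted enantiomer of a Sharpless kinetic resolution.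

Remark on descriptors: the C2 descriptor is R in 4, 6, 8 and 10–14 but S in 9, with no change in spatial arrangement, because the sp2 carbon C3 of 9 outranks the aryl group.

Remark on supply: 1-iodo-2,4,5-trimethoxybenzene is treated as a purchasable compound.

## Route

Step 1
Reactants: 1 3,4,5-trimethoxybenzaldehyde; 2 vinylmagnesium bromide
Product: 3 rac-1-(3,4,5-trimethoxyphenyl)prop-2-en-1-ol
Conditions: 2 (1.2 equiv, 1 M in THF), THF, −20 to 0 °C; then sat. aq NH4Cl
Reagents that add atoms: vinylmagnesium bromide 2, C=C[Mg]Br
Why: Grignard 1,2-addition to a non-enolisable aromatic aldehyde; the carbinol centre is formed racemic and is resolved in step 2. The quench is buffered because the allylic, benzylic alcohol can undergo acid-induced 1,3-transposition.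

Step 2
Reactants: 3 rac-1-(3,4,5-trimethoxyphenyl)prop-2-en-1-ol
Product: 4 (1R)-1-(3,4,5-trimethoxyphenyl)prop-2-en-1-ol
Conditions: Ti(OiPr)4 (0.2 equiv), D-(−)-diisopropyl tartrate (0.24 equiv), t-BuOOH (0.65 equiv), 4 Å MS, CH2Cl2, −20 °C; aq NaOH–brine work-up
Reagents that add atoms: none
Why: Sharpless kinetic resolution: the titanium–tartrate catalyst epoxidises one enantiomer of a secondary allylic alcohol much faster than the other, and conversion a little beyond one half should leave 4 in high enantiomeric purity. With D-(−)-DIPT the fast-reacting enantiomer should be the S alcohol (aryl outranks vinyl, so the descriptor is opposite to that of the alkyl vinyl carbinol series); it is removed as a more polar epoxy alcohol. The configuration of 4 would be confirmed on its MTPA esters before it is carried on.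

Step 3
Reactants: 4 (1R)-1-(3,4,5-trimethoxyphenyl)prop-2-en-1-ol; 5 propargyl bromide
Product: 6 1,2,3-trimethoxy-5-[(1R)-1-(prop-2-yn-1-yloxy)prop-2-en-1-yl]benzene
Conditions: NaH (1.2 equiv), THF–DMF (4:1), 0 °C; then 5 (1.3 equiv), Bu4NI (cat.), 0 °C to rt
Reagents that add atoms: propargyl bromide 5, C#CCBr
Why: Williamson ether synthesis: the sodium alkoxide displaces bromide at the propargylic CH2 (SN2), so no bond at the stereocentre is touched and the configuration is retained. NaH at or below room temperature should not isomerise the propargyl ether to the allene or trigger a Wittig rearrangement.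

Step 4
Reactants: 6 1,2,3-trimethoxy-5-[(1R)-1-(prop-2-yn-1-yloxy)prop-2-en-1-yl]benzene; 7 1-iodo-2,4,5-trimethoxybenzene
Product: 8 (1R)-1-(3,4,5-trimethoxyphenyl)prop-2-en-1-yl 3-(2,4,5-trimethoxyphenyl)prop-2-yn-1-yl ether
Conditions: PdCl2(PPh3)2 (3 mol%), CuI (5 mol%), Et3N–THF (1:1), degassed, rt to 45 °C
Reagents that add atoms: 1-iodo-2,4,5-trimethoxybenzene 7, COc1cc(OC)c(OC)cc1I
Why: Sonogashira coupling of the terminal alkyne with the aryl iodide, which should undergo oxidative addition readily despite its donor groups. Oxygen is excluded to suppress Glaser dimerisation; the allylic ether is not ionised by zerovalent palladium because an alkoxide is a poor leaving group, so the stereocentre stays intact.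

Step 5
Reactants: 8 (1R)-1-(3,4,5-trimethoxyphenyl)prop-2-en-1-yl 3-(2,4,5-trimethoxyphenyl)prop-2-yn-1-yl ether
Product: 9 (2S,4Z)-3-methylidene-4-[(2,4,5-trimethoxyphenyl)methylidene]-2-(3,4,5-trimethoxyphenyl)oxolane
Conditions: Pd(OAc)2 (5 mol%), PPh3 (10 mol%), PhMe (0.05 M, degassed), 60 °C; filtration through basic Al2O3; used at once
Reagents that add atoms: none
Why: Palladium-catalysed 1,6-enyne cycloisomerisation of the Alder-ene family, here ending in a 1,3-diene. A hydridopalladium acetate, formed from Pd(OAc)2 and PPh3 by reduction to zerovalent palladium and re-protonation by the acetic acid released, should add syn across the alkyne with palladium on the tether carbon C4 and hydrogen on the aryl-bearing carbon; the alternative entry, oxidative cyclisation of divalent palladium to a palladacyclopentene, leads to the same product. The alkenyl–palladium bond then inserts the vinyl group in a 5-exo-trig carbopalladation, which forms C3–C4 and closes the oxolane; a 6-endo closure is disfavoured by the three-atom ether tether. The resulting primary alkylpalladium has a single β-hydrogen, the one on C3, so β-hydride elimination can only give the exocyclic C3=CH2 and cannot give a 1,4-diene. Because hydrogen and the new C3–C4 bond are delivered cis across the former triple bond, the aryl group ends up cis to C5, which is the Z benzylidene. No stereocentre is created, and C2 is a spectator that keeps its configuration. The step needs 5-exo regiochemistry, which the tether secures, and it needs the product to survive: the doubly allylic, benzylic C2–H makes aromatising double-bond migration the thermodynamic sink, so the reaction is run without added acid, dilute, and is stopped at full conversion.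

Step 6
Reactants: 9 (2S,4Z)-3-methylidene-4-[(2,4,5-trimethoxyphenyl)methylidene]-2-(3,4,5-trimethoxyphenyl)oxolane
Product: 11 [(2R,3R,4Z)-2-(3,4,5-trimethoxyphenyl)-4-[(2,4,5-trimethoxyphenyl)methylidene]oxolan-3-yl]methanol, via B-alkyl-9-BBN adduct 10 (not isolated)
Conditions: 9-BBN (1.3 equiv, 0.5 M in THF), THF, 0 °C to rt; then 3 M aq NaOH, 30% H2O2, 0 °C to rt
Reagents that add atoms: hydrogen peroxide, OO (hydroxyl oxygen of 11); 9-borabicyclo[3.3.1]nonane, B1C2CCCC1CCC2 (boron bicycle of 10 only)
Why: Hydroboration–oxidation: 9-BBN should add to the 1,1-disubstituted alkene far faster than to the trisubstituted, aryl-conjugated one, with boron on the terminal carbon, to give 10. The four-centre addition should occur on the face of C3=CH2 opposite to the C2 aryl group, so hydrogen enters C3 anti to the aryl group and the CH2B (then CH2OH) arm ends up cis to it (3R in 11). Alkaline peroxide oxidises the C–B bond with retention and should leave the electron-rich styrene untouched.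

Step 7
Reactants: 11 [(2R,3R,4Z)-2-(3,4,5-trimethoxyphenyl)-4-[(2,4,5-trimethoxyphenyl)methylidene]oxolan-3-yl]methanol
Product: 12 tert-butyl(dimethyl){[(2R,3R,4Z)-2-(3,4,5-trimethoxyphenyl)-4-[(2,4,5-trimethoxyphenyl)methylidene]oxolan-3-yl]methoxy}silane
Conditions: TBSCl (1.3 equiv), imidazole (2.5 equiv), DMF, 0 °C to rt
Reagents that add atoms: tert-butyldimethylsilyl chloride, CC(C)(C)[Si](C)(C)Cl
Why: Silylation of the primary alcohol with a silyl chloride and imidazole. The ether removes the one group that could anchor the substrate to a catalyst surface from the wrong face, and it enlarges the C3 substituent that shields that face.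

Step 8
Reactants: 12 tert-butyl(dimethyl){[(2R,3R,4Z)-2-(3,4,5-trimethoxyphenyl)-4-[(2,4,5-trimethoxyphenyl)methylidene]oxolan-3-yl]methoxy}silane
Product: 13 tert-butyl(dimethyl){[(2R,3R,4R)-2-(3,4,5-trimethoxyphenyl)-4-[(2,4,5-trimethoxyphenyl)methyl]oxolan-3-yl]methoxy}silane
Conditions: H2 (1 atm), 5% Pt/C, EtOAc, Et3N (trace), rt
Reagents that add atoms: none
Why: Heterogeneous catalytic hydrogenation, a syn addition from the less hindered face: the C3 silyloxymethyl group and the C2 aryl group occupy one face, so the alkene should adsorb through the other and hydrogen should enter C4 anti to both, which places the benzyl group cis to them (4R). Platinum is chosen over palladium because it is less prone to double-bond migration and to hydrogenolysis of the benzylic C2–O1 bond; the trace of amine keeps the medium non-acidic.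

Step 9
Reactants: 13 tert-butyl(dimethyl){[(2R,3R,4R)-2-(3,4,5-trimethoxyphenyl)-4-[(2,4,5-trimethoxyphenyl)methyl]oxolan-3-yl]methoxy}silane
Product: 14 [(2R,3R,4R)-2-(3,4,5-trimethoxyphenyl)-4-[(2,4,5-trimethoxyphenyl)methyl]oxolan-3-yl]methanol (CNP0238280.1)
Conditions: Bu4NF (1.2 equiv), THF, 0 °C to rt
Reagents that add atoms: none
Why: Fluoride-mediated cleavage of the Si–O bond (desilylation); no stereocentre is involved, and the near-neutral conditions should leave the benzylic ether and the aryl methyl ethers intact.

## Compound list

1 | 3,4,5-trimethoxybenzaldehyde | COc1cc(C=O)cc(OC)c1OC | starting material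
2 | vinylmagnesium bromide | C=C[Mg]Br | starting material
3 | rac-1-(3,4,5-trimethoxyphenyl)prop-2-en-1-ol | C=CC(O)c1cc(OC)c(OC)c(OC)c1 | intermediate
4 | (1R)-1-(3,4,5-trimethoxyphenyl)prop-2-en-1-ol | O[C@@H](c1cc(OC)c(OC)c(OC)c1)C=C | intermediate
5 | propargyl bromide | C#CCBr | starting material
6 | 1,2,3-trimethoxy-5-[(1R)-1-(prop-2-yn-1-yloxy)prop-2-en-1-yl]benzene | C#CCO[C@@H](c1cc(OC)c(OC)c(OC)c1)C=C | intermediate
7 | 1-iodo-2,4,5-trimethoxybenzene | COc1cc(OC)c(OC)cc1I | starting material
8 | (1R)-1-(3,4,5-trimethoxyphenyl)prop-2-en-1-yl 3-(2,4,5-trimethoxyphenyl)prop-2-yn-1-yl ether | COc1cc(OC)c(OC)cc1C#CCO[C@@H](c2cc(OC)c(OC)c(OC)c2)C=C | intermediate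
9 | (2S,4Z)-3-methylidene-4-[(2,4,5-trimethoxyphenyl)methylidene]-2-(3,4,5-trimethoxyphenyl)oxolane | COc1cc(OC)c(OC)cc1/C=C1\CO[C@@H](c2cc(OC)c(OC)c(OC)c2)C1=C | intermediate
10 | 9-{[(2R,3S,4Z)-2-(3,4,5-trimethoxyphenyl)-4-[(2,4,5-trimethoxyphenyl)methylidene]oxolan-3-yl]methyl}-9-borabicyclo[3.3.1]nonane (CH2B cis to the C2 aryl group) | COc1cc(OC)c(OC)cc1/C=C1\CO[C@@H](c2cc(OC)c(OC)c(OC)c2)[C@H]1CB1C2CCCC1CCC2 | intermediate (not isolated)
11 | [(2R,3R,4Z)-2-(3,4,5-trimethoxyphenyl)-4-[(2,4,5-trimethoxyphenyl)methylidene]oxolan-3-yl]methanol | COc1cc(OC)c(OC)cc1/C=C1\CO[C@@H](c2cc(OC)c(OC)c(OC)c2)[C@H]1CO | intermediate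
12 | tert-butyl(dimethyl){[(2R,3R,4Z)-2-(3,4,5-trimethoxyphenyl)-4-[(2,4,5-trimethoxyphenyl)methylidene]oxolan-3-yl]methoxy}silane | COc1cc(OC)c(OC)cc1/C=C1\CO[C@@H](c2cc(OC)c(OC)c(OC)c2)[C@H]1CO[Si](C)(C)C(C)(C)C | intermediate
13 | tert-butyl(dimethyl){[(2R,3R,4R)-2-(3,4,5-trimethoxyphenyl)-4-[(2,4,5-trimethoxyphenyl)methyl]oxolan-3-yl]methoxy}silane (all-cis) | COc1cc(OC)c(OC)cc1C[C@H]1CO[C@@H](c2cc(OC)c(OC)c(OC)c2)[C@H]1CO[Si](C)(C)C(C)(C)C | intermediate
14 | [(2R,3R,4R)-2-(3,4,5-trimethoxyphenyl)-4-[(2,4,5-trimethoxyphenyl)methyl]oxolan-3-yl]methanol (all-cis) | COc1cc(OC)c(OC)cc1C[C@H]1CO[C@@H](c2cc(OC)c(OC)c(OC)c2)[C@H]1CO | target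

## Step count and least certain steps

Total: 9 steps. Longest linear sequence: 9 steps (1 to 14); 5 and 7 enter as purchased reagents.

Step 5 (key step). What may go wrong: after ring closure the palladium hydride can re-add to the diene and walk the double bonds into the ring, ending in aromatisation and loss of the C2 stereocentre; traces of acid on work-up can start the same drift. In addition, the electron-rich, ortho-substituted aryl alkyne may hydropalladate slowly, so that catalyst decay or Diels–Alder dimerisation of the s-cis diene outruns cyclisation.
Fallback (sets out from 4, rejoins at 9): the ring would be closed by an intramolecular Heck reaction instead. 2,4,5-Trimethoxybenzaldehyde would be condensed with methyl 2-[bis(2,2,2-trifluoroethoxy)phosphoryl]-2-bromoacetate (KN(SiMe3)2, 18-crown-6, THF, −78 °C), the Still–Gennari-type Horner–Wadsworth–Emmons variant that places the aryl group cis to the ester. This should give methyl (E)-2-bromo-3-(2,4,5-trimethoxyphenyl)prop-2-enoate F1; a minor geometric isomer would be removed at this stage. Reduction with i-Bu2AlH would give (E)-2-bromo-3-(2,4,5-trimethoxyphenyl)prop-2-en-1-ol F2, and CBr4/PPh3 the allylic bromide (E)-2,3-dibromo-1-(2,4,5-trimethoxyphenyl)prop-1-ene F3. Alkylation of the sodium alkoxide of 4 with F3 would give (1R)-1-(3,4,5-trimethoxyphenyl)prop-2-en-1-yl (E)-2-bromo-3-(2,4,5-trimethoxyphenyl)prop-2-en-1-yl ether F4, in which bromine sits on the future C4 and the aryl group is already cis to the OCH2 carbon. Pd(OAc)2/PPh3 with Ag2CO3 in MeCN at 70 °C should then effect oxidative addition, 5-exo-trig insertion of the vinyl group and β-hydride elimination of the C3 hydrogen, giving 9 with retention of the alkene geometry. Silver carbonate removes HBr as it forms, so no palladium hydride lingers to start the migration.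

Step 6. What may go wrong: erosion of facial selectivity if the borane approaches syn to the aryl group, competing addition to the benzylidene, or decay of the labile diene before it is consumed.
Fallback (sets out from 9, rejoins at 14): the two centres would be set together and not one after the other. Ni(cod)2/PCy3-catalysed addition of pinacolborane across the termini of the s-cis diene (1,4-hydroboration by zerovalent nickel; boron to the unsubstituted CH2 terminus, hydrogen to the benzylidene carbon) should give 2-{[(2S)-4-[(2,4,5-trimethoxyphenyl)methyl]-2-(3,4,5-trimethoxyphenyl)-2,5-dihydrofuran-3-yl]methyl}-4,4,5,5-tetramethyl-1,3,2-dioxaborolane F5. This is an allylboronate with a tetrasubstituted C3=C4 bond and no new stereocentre. NaOH/H2O2 would convert it into [(2S)-4-[(2,4,5-trimethoxyphenyl)methyl]-2-(3,4,5-trimethoxyphenyl)-2,5-dihydrofuran-3-yl]methanol F6. Hydrogenation of F6 with [Ir(cod)(PCy3)(py)]PF6 in CH2Cl2, in which the allylic hydroxyl binds iridium and the C2 aryl group decides the face, should add both hydrogens anti to the aryl group and give 14 directly, without the silyl detour.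

Step 8. What may go wrong: migration of the exocyclic double bond into the ring on the metal surface before hydrogen is added, hydrogenolysis of the benzylic C2–O1 bond, or incomplete discrimination of the two faces.
Fallback (sets out from 12, rejoins at 13): reduction by metal-hydride hydrogen-atom transfer in place of surface hydrogenation, with Mn(dpm)3 (cat.), PhSiH3 and t-BuOOH in i-PrOH at rt. A hydrogen atom should be delivered to C4, because the benzylic radical is the more stabilised one, from the face left open by the silyloxymethyl group; the benzylic radical is then quenched. This manifold does not cleave benzylic C–O bonds and has no surface-bound allyl intermediates. No new compound is involved.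

Step 2. What may go wrong: slow epoxidation of a terminal vinyl carbinol and incomplete kinetic discrimination, so that the recovered alcohol is not enantiopure at a practical conversion; Lewis-acid ionisation of the doubly activated carbinol.
Fallback (sets out from 3, rejoins at 4): enzymatic acylation. Immobilised Candida antarctica lipase B with vinyl acetate in MTBE should acetylate the R alcohol and leave the S alcohol. The (1R)-1-(3,4,5-trimethoxyphenyl)prop-2-en-1-yl acetate F7 would be separated and cleaved with K2CO3 in MeOH to give 4, at the cost of one extra step.

## Further compounds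

F1 | step 5 | methyl (E)-2-bromo-3-(2,4,5-trimethoxyphenyl)prop-2-enoate | COC(=O)/C(Br)=C\c1cc(OC)c(OC)cc1OC
F2 | step 5 | (E)-2-bromo-3-(2,4,5-trimethoxyphenyl)prop-2-en-1-ol | OC/C(Br)=C\c1cc(OC)c(OC)cc1OC
F3 | step 5 | (E)-2,3-dibromo-1-(2,4,5-trimethoxyphenyl)prop-1-ene | BrC/C(Br)=C\c1cc(OC)c(OC)cc1OC
F4 | step 5 | (1R)-1-(3,4,5-trimethoxyphenyl)prop-2-en-1-yl (E)-2-bromo-3-(2,4,5-trimethoxyphenyl)prop-2-en-1-yl ether | COc1cc(OC)c(OC)cc1/C=C(Br)\CO[C@@H](c2cc(OC)c(OC)c(OC)c2)C=C
F5 | step 6 | 2-{[(2S)-4-[(2,4,5-trimethoxyphenyl)methyl]-2-(3,4,5-trimethoxyphenyl)-2,5-dihydrofuran-3-yl]methyl}-4,4,5,5-tetramethyl-1,3,2-dioxaborolane | COc1cc(OC)c(OC)cc1CC1=C(CB2OC(C)(C)C(C)(C)O2)[C@H](c2cc(OC)c(OC)c(OC)c2)OC1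
F6 | step 6 | [(2S)-4-[(2,4,5-trimethoxyphenyl)methyl]-2-(3,4,5-trimethoxyphenyl)-2,5-dihydrofuran-3-yl]methanol | COc1cc(OC)c(OC)cc1CC1=C(CO)[C@H](c2cc(OC)c(OC)c(OC)c2)OC1
F0 | step 8 | none | none
F7 | step 2 | (1R)-1-(3,4,5-trimethoxyphenyl)prop-2-en-1-yl acetate | CC(=O)O[C@@H](c1cc(OC)c(OC)c(OC)c1)C=C
A1 | alternative 1 | 2-{[(3R,4R,5R)-4-({[tert-butyl(dimethyl)silyl]oxy}methyl)-5-(3,4,5-trimethoxyphenyl)oxolan-3-yl]methyl}-4,5-dimethoxyphenol (all-cis) | Oc1cc(OC)c(OC)cc1C[C@H]1CO[C@@H](c2cc(OC)c(OC)c(OC)c2)[C@H]1CO[Si](C)(C)C(C)(C)C
A2 | alternative 1 | tert-butyl(dimethyl){[all-cis-4-(prop-2-yn-1-yl)-2-(3,4,5-trimethoxyphenyl)oxolan-3-yl]methoxy}silane | C#CC[C@H]1CO[C@@H](c2cc(OC)c(OC)c(OC)c2)[C@H]1CO[Si](C)(C)C(C)(C)C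
A3 | alternative 1 | pentacarbonyl[methoxy(1-methoxyvinyl)carbene]chromium, (CO)5Cr=C(OMe)C(OMe)=CH2 | COC(=C)C(OC)=[Cr].[C-]#[O+].[C-]#[O+].[C-]#[O+].[C-]#[O+].[C-]#[O+]
A4 | alternative 2 | triisopropyl{[(2R,3R,4R)-2-(3,4,5-trimethoxyphenyl)-4-[(2,4,5-trimethoxyphenyl)methyl]oxolan-3-yl]methoxy}silane | COc1cc(OC)c(OC)cc1C[C@H]1CO[C@@H](c2cc(OC)c(OC)c(OC)c2)[C@H]1CO[Si](C(C)C)(C(C)C)C(C)C
A5 | alternative 2 | (2R,3R)-4-hydroxy-3-[(2,4,5-trimethoxyphenyl)methyl]-2-{[(triisopropylsilyl)oxy]methyl}-1-(3,4,5-trimethoxyphenyl)butan-1-one | COc1cc(OC)c(OC)cc1C[C@@H](CO)[C@H](CO[Si](C(C)C)(C(C)C)C(C)C)C(=O)c1cc(OC)c(OC)c(OC)c1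
A6 | alternative 3 | cis-fused furofuranone with endo 3,4,5-trimethoxyphenyl and exo 2,4,5-trimethoxyphenyl groups | COc1cc(OC)c(OC)cc1[C@@H]2[C@H]1CO[C@@H](c3cc(OC)c(OC)c(OC)c3)[C@H]1C(=O)O2
A7 | alternative 3 | trans-3-diazo-4-{[(3,4,5-trimethoxyphenyl)methoxy]methyl}-5-(2,4,5-trimethoxyphenyl)oxolan-2-one | COc1cc(OC)c(OC)cc1[C@@H]1[C@@H](COCc2cc(OC)c(OC)c(OC)c2)C(=[N+]=[N-])C(=O)O1
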